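The runs come from a simulation on assumed constants; scatter was added.

Every molecule of third reagent charged stands in one of three places: still free, in product, or, two at a time, in homo dimer.

| flask | substrate | partner | second reagent | third reagent | capture agent | temperature | remark | time |
|---|---|---|---|---|---|---|---|---|
| birch | 0.31 M | 0.372 M | 0.217 M | 1.24 M | 0.021 M | 45 °C | run made earlier |  |
| oak | 0.31 M | 0.372 M | 0.217 M | 1.24 M | 0.046 M | 80 °C | run made earlier |  |
| maple | 0.31 M | 0.372 M | 0.33 M | 1.24 M | 0.031 M | 45 °C | run made earlier |  |
| alpha | 0.31 M | 0.372 M | 0.217 M | 1.24 M | 0.0310 M | 110 °C |  | 50 h |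
| theta | 0.31 M | 0.372 M | 0.217 M | 1.24 M | 0.0310 M |  | at 50 °C until 40 h, from then on at 110 °C | 50 h |
| beta | 0.31 M | 0.372 M | 0.217 M | 1.24 M | 0.0310 M | 80 °C |  | 50 h |
| zeta | 0.31 M | 0.372 M | 0.217 M | 1.24 M | 0.0310 M | 50 °C |  | 50 h |

| run | time / h | product / % |
|---|---|---|
| birch | 144 | 14.7 |
| birch | 288 | 16.3 |
| birch | 480 | 19.0 |
| birch | 600 | 17.3 |
| birch | 720 | 17.4 |
| birch | 960 | 18.6 |
| oak | 12.0 | 21.5 |
| oak | 20.0 | 25.3 |
| oak | 40.0 | 24.5 |
| oak | 72.0 | 27.1 |
| oak | 120 | 25.6 |
| oak | 192 | 24.0 |
| maple | 96.0 | 11.2 |
| maple | 240 | 20.3 |
| maple | 480 | 18.6 |
| maple | 720 | 20.7 |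
| maple | 960 | 18.8 |

(scatter of a reading: 1 percentage point)

- steps thought possible: substrate + partner -> intermediate A; second reagent + intermediate A -> intermediate B; third reagent + intermediate B -> product; 2 third reagent -> homo dimer; intermediate A + capture agent -> trapped intermediate

- which flask leads in amount of product, in percent of the substrate charged ("all alike" within 1.5 percentage points) (alpha / theta / beta / zeta / all alike)
- how much product is there at the end, in percent of the substrate charged: alpha
- how much product is there at the end, in percent of the substrate charged: theta
- how much product is there at the end, in percent of the substrate charged: beta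
- how much product is there at the end, in percent of the substrate charged: zeta

The readings level off far below the substrate charged, and I read each plateau as the point where the free term of that balance has dropped out. Birch's last four readings averaged 18.1%, which gave 4.52% for φ, the fraction of the charged third reagent that ended in product and not in homo dimer (a selectivity). Oak's last five averaged 25.3%, so φ was 6.33% there. Oak differed from birch in capture agent as well as in temperature, but I chose to read the rise as one of heat, which gave an apparent energy difference of 8.98 kJ mol⁻¹. Carried to 110 °C, that gave φ = 8.04%, or 32.1% of the substrate for alpha.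

My second way assumed that each capture agent cost one product. I added the capture agent back to the birch and oak plateaus, extrapolated the sums in the same manner, and subtracted alpha's capture agent. That gave 46.5%, so the two ways parted by 14 percentage points and one of them cheated. Maple tested this, being at birch's temperature with more capture agent. Its last four readings averaged 19.6%, so the plain plateaus of maple and birch differed by 1.5 points, while the sums differed by 4.8 points. Maple also held more second reagent, so the test was not clean, but I kept the first way. I expected beta near oak's plateau, and theta, which shares out its third reagent at two temperatures, between the cold and hot plateaus.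

The forecast put alpha first, with 44% for alpha, above my figure, then 29% for theta, 30% for beta and 10% for zeta. One of its grounds was: “The capture agent seems to take the first A formed, roughly one for one.”

The simulation gave 33.9% for alpha, 21.1% for theta, 26.1% for beta and 7.37% for zeta, so alpha led.

    substrate + partner → intermediate A (k = 9.31 × 10⁻⁶ M⁻¹ s⁻¹, Ea = 86.0 kJ mol⁻¹)
    second reagent + intermediate A → intermediate B (k = 3.88 × 10⁻⁵ M⁻¹ s⁻¹, Ea = 83.0 kJ mol⁻¹)
    third reagent + intermediate B → product (k = 1.07 × 10⁻⁴ M⁻¹ s⁻¹, Ea = 70.0 kJ mol⁻¹)
    2 third reagent → homo dimer (k = 4.36 × 10⁻⁵ M⁻¹ s⁻¹, Ea = 66.0 kJ mol⁻¹)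
    intermediate A + capture agent → trapped intermediate (k = 1.25 × 10⁻⁴ M⁻¹ s⁻¹, Ea = 78.0 kJ mol⁻¹)
    (constants at 50 °C)

Alpha's product means φ = 8.48% against my 8.04%, with third reagent at 0% of its charge and homo dimer at 0.567 M. The path to homo dimer is the main reason why alpha's product falls short of the substrate charged: with that step taken away, alpha reaches 70.0%. The consumption of capture agent is not the reason, since alpha stands at 32.9% without it. For zeta's neighbour, read at 8.0 d at 50 °C, birch's φ carried over gives 4.76%, or 19.0% of the substrate. The computed product there is 18.5%, with third reagent at 0.0600% of its charge.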